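**Retrosynthetic overview**
1. The last skeletal bond is C4(upper)–C6(lower), made by a Friedel–Crafts flavanylation that is intramolecular through a glutarate bridge between the two O-3 atoms (cis delivery, 4β). The upper unit comes from (2R,3R)-fustin.
2. The lower unit (tetra-O-benzyl mesquitol) comes from a trans-dihydroflavonol and that from a (2S)-flavanone: C3–O is added anti to the C2 aryl group (Rubottom oxidation), then the C4 carbonyl is removed.
3. The flavanone comes from an ortho-fluoroaryl methyl N-sulfinyl ketimine and the ring B aldehyde: aldol addition (C2–C3) and SNAr closure (O1–C8a) in one flask. The purchased sulfur stereocentre sets C2, and C2 sets C3.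
4. Enabling feature: in the lower unit C4 is bonded to C4a, ortho to C8a of ring A. At the imine/ketone level C4 makes C3–H acidic and the C8a–F bond (next to O8) displaceable, so the aldehyde C2=O1 is inserted between C3 and C8a.
5. Ring order: ring C of the lower unit (step 4), then a temporary 14-membered ring closed together with the interflavan bond (step 11) and opened in step 12. Rings A, B and C of the upper unit are bought with fustin.

Key step: step 4

Remark 1: the (R)-sulfinyl auxiliary is assumed to steer the aldehyde to the face that gives the (S)-carbinol and so the (2S)-flavanone; if the sense is the opposite, the (S)-sulfinamide is used and nothing else changes.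
Remark 2: compounds 14, 18 and 19 are drawn as the 3,4-trans isomers expected to predominate; their C4 epimers react in the same way, because C4 is reduced (step 6) or ionised (step 11) later.

Step 1
Reactants: 1 3-fluorobenzene-1,2-diol
Product: 2 1,2-bis(benzyloxy)-3-fluorobenzene
Conditions: BnBr, K2CO3, DMF, 60 °C
Reagents that add atoms: benzyl bromide, BrCc1ccccc1
Why: Williamson etherification of both phenols gives benzyl ethers that are removed only in the last step.

Step 2
Reactants: 2 1,2-bis(benzyloxy)-3-fluorobenzene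
Product: 4 1-[3,4-bis(benzyloxy)-2-fluorophenyl]ethan-1-one, via aryllithium 3 (not isolated)
Conditions: n-BuLi, THF, −78 °C; N-methoxy-N-methylacetamide, −78 °C; H2O
Reagents that add atoms: N-methoxy-N-methylacetamide, CC(=O)N(C)OC
Why: Directed ortho-metalation at the ring C–H next to fluorine (the site lithiated in 3-fluoro-1,2-dialkoxybenzenes) is kept at −78 °C to avoid aryne formation and benzylic metalation, and the Weinreb ketone synthesis then gives the methyl ketone without over-addition.

Step 3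
Reactants: 4 1-[3,4-bis(benzyloxy)-2-fluorophenyl]ethan-1-one; 5 (R)-2-methylpropane-2-sulfinamide
Product: 6 (R)-N-{(E)-1-[3,4-bis(benzyloxy)-2-fluorophenyl]ethylidene}-2-methylpropane-2-sulfinamide
Conditions: Ti(OEt)4, THF, 70 °C
Reagents that add atoms: none
Why: Ti(OEt)4-mediated condensation of an aryl methyl ketone with tert-butanesulfinamide should give the E N-sulfinyl ketimine, which carries the only purchased stereocentre used for the lower unit.

Step 4
Reactants: 6 (R)-N-{(E)-1-[3,4-bis(benzyloxy)-2-fluorophenyl]ethylidene}-2-methylpropane-2-sulfinamide; 7 3,4-bis(benzyloxy)benzaldehyde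
Product: 11 (2S)-7,8-bis(benzyloxy)-2-[3,4-bis(benzyloxy)phenyl]chroman-4-one, via magnesium metalloenamine 8 (not isolated), via magnesium aldolate 9 (not isolated), via sulfinyl imine 10 (not isolated)
Conditions: LiN(i-Pr)2, THF, −78 °C; MgBr2·OEt2; 7, −78 °C; DMPU, −78 → 0 °C; 1 M aq. HCl, THF, 23 °C
Reagents that add atoms: water, O
Why: Proposed new method: LiN(i-Pr)2 removes a methyl proton of 6, the metalloenamine 8 adds to aldehyde 7 (C2–C3 bond) through a closed, magnesium-bridged chair-like transition state, and the alkoxide 9 then displaces fluoride at C8a by intramolecular addition–elimination (SNAr, O1–C8a bond), because C8a is ortho to the ring carbon that carries the electron-poor C=N–S(O) group; aqueous acid hydrolyses imine 10 to the ketone and the sulfinamide. The closest known reaction types are the auxiliary-controlled aldol addition of metalloenamines from N-tert-butanesulfinyl aryl methyl ketimines to aldehydes and the base-mediated SNAr closure of β-hydroxy ortho-fluoroaryl ketones to chroman-4-ones; joining them in one flask with the imine as the activating group is new. Ring C closes as a six-membered ring at the aromatic carbon C8a, exo with respect to the departing C–F bond, while the charge of the σ-adduct is taken up by the C8a=C4a–C4=N system inside the new ring. The only new stereocentre, C2, is fixed in the C–C bond-forming event by the sulfur stereocentre of the auxiliary. The step needs ring closure to outrun retro-aldol cleavage and E1cB dehydration: magnesium chelation holds the aldolate at low temperature, no base strong enough to re-form an azaenolate remains, and the ortho imine together with the inductive pull of the C8 oxygen makes C8a the only electrophilic aryl carbon.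

Step 5
Reactants: 11 (2S)-7,8-bis(benzyloxy)-2-[3,4-bis(benzyloxy)phenyl]chroman-4-one
Product: 13 (2R,3R)-7,8-bis(benzyloxy)-2-[3,4-bis(benzyloxy)phenyl]-3-hydroxychroman-4-one, via silyl enol ether 12 (not isolated)
Conditions: Me3SiOTf, Et3N, CH2Cl2, 0 °C; dimethyldioxirane, acetone, −40 °C; citric acid, MeOH, 23 °C
Reagents that add atoms: dimethyldioxirane, CC1(C)OO1
Why: In this Rubottom oxidation soft enolisation avoids a free enolate (no ring opening at C2), and the dioxirane should attack the C3=C4 enol ether on the face opposite the C2 aryl group, so the new C3–O bond is trans to it (substrate control from C2).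

Step 6
Reactants: 13 (2R,3R)-7,8-bis(benzyloxy)-2-[3,4-bis(benzyloxy)phenyl]-3-hydroxychroman-4-one
Product: 15 (2R,3S)-7,8-bis(benzyloxy)-2-[3,4-bis(benzyloxy)phenyl]chroman-3-ol, via 3,4-diol 14 (not isolated)
Conditions: NaBH4, THF/MeOH, 0 °C; then crude diol, Et3SiH, CF3CO2H, CH2Cl2, −20 °C
Reagents that add atoms: none
Why: Ketone reduction followed by ionic hydrogenation of the C4 benzylic cation (stabilised by the para C7 oxygen and the ortho ring oxygen) removes the activating carbonyl, as in the known conversion of dihydroflavonols to flavan-3-ols, and leaves C2 and C3 untouched.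

Step 7
Reactants: 16 (2R,3R)-fustin
Product: 17 (2R,3R)-7-(benzyloxy)-2-[3,4-bis(benzyloxy)phenyl]-3-hydroxychroman-4-one
Conditions: BnBr, K2CO3, DMF, 23 °C
Reagents that add atoms: benzyl bromide, BrCc1ccccc1
Why: Williamson etherification with a carbonate base is selective for the three phenols over the secondary 3-OH and is mild enough to keep the trans-dihydroflavonol intact.

Step 8
Reactants: 17 (2R,3R)-7-(benzyloxy)-2-[3,4-bis(benzyloxy)phenyl]-3-hydroxychroman-4-one
Product: 19 (2R,3S,4R)-7-(benzyloxy)-2-[3,4-bis(benzyloxy)phenyl]-4-methoxychroman-3-ol, via 3,4-diol 18 (not isolated)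
Conditions: NaBH4, THF/MeOH, 0 °C; then camphorsulfonic acid to pH 3, MeOH, 23 °C
Reagents that add atoms: methanol, CO
Why: Ketone reduction and acid-catalysed SN1 exchange of the benzylic 4-OH with methanol give a storable C4 leaving group while the 3-OH stays free for the tether.

Step 9
Reactants: 15 (2R,3S)-7,8-bis(benzyloxy)-2-[3,4-bis(benzyloxy)phenyl]chroman-3-ol
Product: 20 5-{[(2R,3S)-7,8-bis(benzyloxy)-2-[3,4-bis(benzyloxy)phenyl]chroman-3-yl]oxy}-5-oxopentanoic acid
Conditions: glutaric anhydride, 4-(dimethylamino)pyridine, Et3N, CH2Cl2, 23 °C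
Reagents that add atoms: glutaric anhydride, O=C1CCCC(=O)O1
Why: Nucleophile-catalysed ring opening of the cyclic anhydride by the secondary 3-OH installs the first half of the tether.

Step 10
Reactants: 20 5-{[(2R,3S)-7,8-bis(benzyloxy)-2-[3,4-bis(benzyloxy)phenyl]chroman-3-yl]oxy}-5-oxopentanoic acid; 19 (2R,3S,4R)-7-(benzyloxy)-2-[3,4-bis(benzyloxy)phenyl]-4-methoxychroman-3-ol
Product: 21 (2R,3S,4R)-7-(benzyloxy)-2-[3,4-bis(benzyloxy)phenyl]-4-methoxychroman-3-yl (2R,3S)-7,8-bis(benzyloxy)-2-[3,4-bis(benzyloxy)phenyl]chroman-3-yl pentanedioate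
Conditions: EDC·HCl, 4-(dimethylamino)pyridine, CH2Cl2, 0 → 23 °C
Reagents that add atoms: none
Why: Steglich esterification joins the two flavan units through their 3-oxygens under neutral conditions that do not touch the acid-labile C4 methoxy group.

Step 11
Reactants: 21 (2R,3S,4R)-7-(benzyloxy)-2-[3,4-bis(benzyloxy)phenyl]-4-methoxychroman-3-yl (2R,3S)-7,8-bis(benzyloxy)-2-[3,4-bis(benzyloxy)phenyl]chroman-3-yl pentanedioate
Product: 22 glutarate-bridged dimer with the upper C4 bonded to the lower C6 (4β and cis to O-3; 14-membered ring)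
Conditions: Me3SiOTf (0.2 equiv), CH2Cl2 (1 mM), −40 → −20 °C
Reagents that add atoms: none
Why: In this intramolecular Friedel–Crafts flavanylation Me3SiOTf ionises C4–OMe and the tether on the β-oriented O-3 should deliver C6 of the lower ring A (para to O1 and ortho to O7, and more nucleophilic than C5, whose only para donor, the doubly flanked 8-benzyloxy group, is twisted out of conjugation) to the β-face of the cation, so that C4 is set cis to O-3, in line with diester-tethered couplings of this kind that override the usual 3,4-trans preference of untethered flavanylations.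

Step 12
Reactants: 22 glutarate-bridged dimer with the upper C4 bonded to the lower C6 (4β and cis to O-3; 14-membered ring)
Product: 23 hepta-O-benzyl fisetinidol-(4β→6)-mesquitol
Conditions: NaOMe, MeOH/THF, 40 °C
Reagents that add atoms: none
Why: Base-catalysed transesterification releases both secondary alcohols and removes the tether without affecting any stereocentre.

Step 13
Reactants: 23 hepta-O-benzyl fisetinidol-(4β→6)-mesquitol
Product: 24 CNP0252692.1 (fisetinidol-(4β→6)-mesquitol)
Conditions: H2 (1 atm), Pd(OH)2/C, THF/MeOH/H2O, 23 °C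
Reagents that add atoms: none
Why: Hydrogenolysis of the seven benzyl ethers under neutral conditions of the kind used for benzylated proanthocyanidins should leave the interflavan bond and the benzylic ring C–O bonds intact.

**Compound list**
1 | 3-fluorobenzene-1,2-diol (3-fluorocatechol) | Oc1cccc(F)c1O | starting material
2 | 1,2-bis(benzyloxy)-3-fluorobenzene | Fc1cccc(OCc2ccccc2)c1OCc1ccccc1 | intermediate
3 | [3,4-bis(benzyloxy)-2-fluorophenyl]lithium | [Li]c1ccc(OCc2ccccc2)c(OCc2ccccc2)c1F | intermediate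
4 | 1-[3,4-bis(benzyloxy)-2-fluorophenyl]ethan-1-one | CC(=O)c1ccc(OCc2ccccc2)c(OCc2ccccc2)c1F | intermediate
5 | (R)-2-methylpropane-2-sulfinamide | CC(C)(C)[S@@](=O)N | starting material
6 | (R)-N-{(E)-1-[3,4-bis(benzyloxy)-2-fluorophenyl]ethylidene}-2-methylpropane-2-sulfinamide | CC(C)(C)[S@@](=O)/N=C(\C)c1ccc(OCc2ccccc2)c(OCc2ccccc2)c1F | intermediate
7 | 3,4-bis(benzyloxy)benzaldehyde | O=Cc1ccc(OCc2ccccc2)c(OCc2ccccc2)c1 | starting material
8 | bromomagnesium metalloenamine, (R)-N-(bromomagnesio)-N-{1-[3,4-bis(benzyloxy)-2-fluorophenyl]ethenyl}-2-methylpropane-2-sulfinamide | C=C(c1ccc(OCc2ccccc2)c(OCc2ccccc2)c1F)N([Mg]Br)[S@](=O)C(C)(C)C | intermediate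
9 | bromomagnesium aldolate, (R)-N-{(1E,3S)-1-[3,4-bis(benzyloxy)-2-fluorophenyl]-3-[3,4-bis(benzyloxy)phenyl]-3-[(bromomagnesio)oxy]propylidene}-2-methylpropane-2-sulfinamide | CC(C)(C)[S@@](=O)/N=C(\C[C@H](O[Mg]Br)c1ccc(OCc2ccccc2)c(OCc2ccccc2)c1)c1ccc(OCc2ccccc2)c(OCc2ccccc2)c1F | intermediate
10 | (R)-N-{(2S,4E)-7,8-bis(benzyloxy)-2-[3,4-bis(benzyloxy)phenyl]chroman-4-ylidene}-2-methylpropane-2-sulfinamide | c1cc2c(c(OCc3ccccc3)c1OCc1ccccc1)O[C@H](c1ccc(OCc3ccccc3)c(OCc3ccccc3)c1)C/C2=N\[S@](=O)C(C)(C)C | intermediate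
11 | (2S)-7,8-bis(benzyloxy)-2-[3,4-bis(benzyloxy)phenyl]chroman-4-one | c1cc2c(c(OCc3ccccc3)c1OCc1ccccc1)O[C@H](c1ccc(OCc3ccccc3)c(OCc3ccccc3)c1)CC2=O | intermediate
12 | (2S)-7,8-bis(benzyloxy)-2-[3,4-bis(benzyloxy)phenyl]-4-(trimethylsilyloxy)-2H-chromene | c1cc2c(c(OCc3ccccc3)c1OCc1ccccc1)O[C@H](c1ccc(OCc3ccccc3)c(OCc3ccccc3)c1)C=C2O[Si](C)(C)C | intermediate
13 | (2R,3R)-7,8-bis(benzyloxy)-2-[3,4-bis(benzyloxy)phenyl]-3-hydroxychroman-4-one | c1cc2c(c(OCc3ccccc3)c1OCc1ccccc1)O[C@H](c1ccc(OCc3ccccc3)c(OCc3ccccc3)c1)[C@@H](O)C2=O | intermediate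
14 | (2R,3S,4R)-7,8-bis(benzyloxy)-2-[3,4-bis(benzyloxy)phenyl]chromane-3,4-diol | c1cc2c(c(OCc3ccccc3)c1OCc1ccccc1)O[C@H](c1ccc(OCc3ccccc3)c(OCc3ccccc3)c1)[C@@H](O)[C@@H]2O | intermediate
15 | (2R,3S)-7,8-bis(benzyloxy)-2-[3,4-bis(benzyloxy)phenyl]chroman-3-ol (tetra-O-benzyl mesquitol) | c1cc2c(c(OCc3ccccc3)c1OCc1ccccc1)O[C@H](c1ccc(OCc3ccccc3)c(OCc3ccccc3)c1)[C@@H](O)C2 | intermediate
16 | (2R,3R)-fustin, (2R,3R)-2-(3,4-dihydroxyphenyl)-3,7-dihydroxychroman-4-one | Oc1ccc2c(c1)O[C@H](c1ccc(O)c(O)c1)[C@@H](O)C2=O | starting material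
17 | (2R,3R)-7-(benzyloxy)-2-[3,4-bis(benzyloxy)phenyl]-3-hydroxychroman-4-one | c1ccccc1COc1ccc2c(c1)O[C@H](c1ccc(OCc3ccccc3)c(OCc3ccccc3)c1)[C@@H](O)C2=O | intermediate
18 | (2R,3S,4R)-7-(benzyloxy)-2-[3,4-bis(benzyloxy)phenyl]chromane-3,4-diol | c1ccccc1COc1ccc2c(c1)O[C@H](c1ccc(OCc3ccccc3)c(OCc3ccccc3)c1)[C@@H](O)[C@@H]2O | intermediate
19 | (2R,3S,4R)-7-(benzyloxy)-2-[3,4-bis(benzyloxy)phenyl]-4-methoxychroman-3-ol | c1ccccc1COc1ccc2c(c1)O[C@H](c1ccc(OCc3ccccc3)c(OCc3ccccc3)c1)[C@@H](O)[C@@H]2OC | intermediate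
20 | 5-{[(2R,3S)-7,8-bis(benzyloxy)-2-[3,4-bis(benzyloxy)phenyl]chroman-3-yl]oxy}-5-oxopentanoic acid | c1cc2c(c(OCc3ccccc3)c1OCc1ccccc1)O[C@H](c1ccc(OCc3ccccc3)c(OCc3ccccc3)c1)[C@@H](OC(=O)CCCC(O)=O)C2 | intermediate
21 | (2R,3S,4R)-7-(benzyloxy)-2-[3,4-bis(benzyloxy)phenyl]-4-methoxychroman-3-yl (2R,3S)-7,8-bis(benzyloxy)-2-[3,4-bis(benzyloxy)phenyl]chroman-3-yl pentanedioate (mixed glutarate diester through both O-3 atoms) | c1ccccc1COc1ccc2c(c1)O[C@H](c1ccc(OCc3ccccc3)c(OCc3ccccc3)c1)[C@@H](OC(=O)CCCC(=O)O[C@H]1Cc3ccc(OCc4ccccc4)c(OCc4ccccc4)c3O[C@@H]1c1ccc(OCc3ccccc3)c(OCc3ccccc3)c1)[C@@H]2OC | intermediate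
22 | glutarate-bridged dimer with the upper C4 bonded to the lower C6 (4β and cis to O-3; 14-membered ring) | c1ccccc1COc1ccc2c(c1)O[C@H](c1ccc(OCc3ccccc3)c(OCc3ccccc3)c1)[C@@H](OC(=O)CCCC(=O)O[C@H]1Cc3cc5c(OCc4ccccc4)c(OCc4ccccc4)c3O[C@@H]1c1ccc(OCc3ccccc3)c(OCc3ccccc3)c1)[C@H]25 | intermediate
23 | hepta-O-benzyl fisetinidol-(4β→6)-mesquitol | c1ccccc1COc1ccc2c(c1)O[C@H](c1ccc(OCc3ccccc3)c(OCc3ccccc3)c1)[C@@H](O)[C@H]2c1cc2c(c(OCc3ccccc3)c1OCc1ccccc1)O[C@H](c1ccc(OCc3ccccc3)c(OCc3ccccc3)c1)[C@@H](O)C2 | intermediate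
24 | CNP0252692.1, fisetinidol-(4β→6)-mesquitol | Oc1ccc2c(c1)O[C@H](c1ccc(O)c(O)c1)[C@@H](O)[C@H]2c1cc2c(c(O)c1O)O[C@H](c1ccc(O)c(O)c1)[C@@H](O)C2 | target

**Step count and risks**
Total steps: 13. Longest linear sequence: 11 steps (steps 1–6, then 9–13); the upper unit joins after 2 steps (steps 7 and 8).

Step 4 (Proposed new method). The magnesium aldolate may revert by retro-aldol cleavage or lose water by E1cB elimination faster than it closes onto the electron-rich fluoroarene, and facial control by the auxiliary may erode on warming. The fallback uses known chemistry, sets out from 4 and comes back at 11. KOH in DMSO/H2O replaces the activated ortho-fluorine by hydroxide (SNAr) to give 1-[3,4-bis(benzyloxy)-2-hydroxyphenyl]ethan-1-one F1. Condensation with N,N-dimethylformamide dimethyl acetal and ring closure with aqueous HCl gives 7,8-bis(benzyloxy)-4H-chromen-4-one F2. Catalytic asymmetric conjugate addition of [3,4-bis(benzyloxy)phenyl]boronic acid (Pd(OCOCF3)2 with the enantiomer of a pyridine–oxazoline ligand that delivers the 2S product) then gives 11. In this fallback ring C is made first and C2 is set by the catalyst in a C–aryl bond formation.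

Step 11. Intermolecular oligomerisation may compete with closure of the 14-membered ring, participation by the C3 ester may steer attack to the α-face, ring closure may take place at C5 of the lower ring A instead of C6, or the cation may be lost by elimination. The fallback is the untethered, acid-catalysed flavanylation of the free phenols; it sets out from 15 and 16 and comes back at 24. Hydrogenolysis of 15 (H2, Pd(OH)2/C) gives (2R,3S)-mesquitol F3. NaBH4 reduction of fustin 16 in ethanol gives (2R,3S,4R)-2-(3,4-dihydroxyphenyl)chromane-3,4,7-triol F4. F3 and F4 are condensed in dilute aqueous HCl at 23 °C, a reaction type that gives both C4 epimers, and the 4β isomer 24 is separated by chromatography on Sephadex LH-20.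

Step 5. The dioxirane may over-oxidise the electron-rich rings, attack of the enol ether may not be fully face-selective, or the ring may open at C2 during enolisation. The fallback sets out from 11 and comes back at 15, so that step 6 is not needed. NaBH4 reduction gives (2S,4S)-7,8-bis(benzyloxy)-2-[3,4-bis(benzyloxy)phenyl]chroman-4-ol F5. Dehydration (p-toluenesulfonic acid, toluene, 60 °C) gives (2S)-7,8-bis(benzyloxy)-2-[3,4-bis(benzyloxy)phenyl]-2H-chromene F6. Hydroboration–oxidation (BH3·THF; then H2O2, NaOH) places boron on C3 anti to the C2 aryl group and gives 15.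

**Further compounds**
F1 | step 4 | 1-[3,4-bis(benzyloxy)-2-hydroxyphenyl]ethan-1-one | CC(=O)c1ccc(OCc2ccccc2)c(OCc2ccccc2)c1O
F2 | step 4 | 7,8-bis(benzyloxy)-4H-chromen-4-one | O=c1ccoc2c1ccc(OCc1ccccc1)c2OCc1ccccc1
F3 | step 11 | (2R,3S)-mesquitol, (2R,3S)-2-(3,4-dihydroxyphenyl)chromane-3,7,8-triol | c1cc2c(c(O)c1O)O[C@H](c1ccc(O)c(O)c1)[C@@H](O)C2
F4 | step 11 | (2R,3S,4R)-2-(3,4-dihydroxyphenyl)chromane-3,4,7-triol | Oc1ccc2c(c1)O[C@H](c1ccc(O)c(O)c1)[C@@H](O)[C@@H]2O
F5 | step 5 | (2S,4S)-7,8-bis(benzyloxy)-2-[3,4-bis(benzyloxy)phenyl]chroman-4-ol | c1cc2c(c(OCc3ccccc3)c1OCc1ccccc1)O[C@H](c1ccc(OCc3ccccc3)c(OCc3ccccc3)c1)C[C@@H]2O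
F6 | step 5 | (2S)-7,8-bis(benzyloxy)-2-[3,4-bis(benzyloxy)phenyl]-2H-chromene | c1cc2c(c(OCc3ccccc3)c1OCc1ccccc1)O[C@H](c1ccc(OCc3ccccc3)c(OCc3ccccc3)c1)C=C2
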